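## Retrosynthetic overview

1. Ring A, the 42-membered lactone (C1–C41 plus the ring oxygen; the only ring, closed last), is cut at C33–C34 inside the stereocentre-free hexamethylene bridge C32–C37. C33 becomes a primary bromide three carbons from the C31 oxygen, C34 the end of a pent-4-enyl chain on the C38=C39 Z-alkene, and a one-pot 9-BBN hydroboration/Pd-catalysed alkyl–alkyl Suzuki–Miyaura macrocyclisation joins them. These two unhindered methylenes, remote from every stereocentre and from the other alkenes, are the feature that makes the closure possible.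
2. The seco ester comes from a Stille coupling at C3–C4 between a C4–C33 (Z)-vinylstannane and the (Z)-3-iodoacrylate of the C34–C50 alcohol. The lactone C–O bond is thus made early as a simple ester, and the (2Z,4Z)-dienoate never passes through an activated acid.
3. The C4–C33 chain comes from Felkin addition of a C20–C33 (Z)-vinyllithium to a C5–C19 aldehyde (sets C19). Both Z-trisubstituted alkenes arise from Stork–Zhao iodo-olefination of β-silyloxy aldehydes.
4. Hidden repeat: C5–C17 and C21–C33 are the same C13 chain with the same three carbinol configurations at two oxidation levels. One bis-dithiane alcohol is built by two anion-relay linchpin couplings from two 4-oxygenated 1,2-epoxybutanes, (S)-epichlorohydrin and a silyl dithiane. It is desulfurised to the all-syn 1,5-triol, or hydrolysed and anti-reduced to the all-anti 1,3-polyol.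
5. The C34–C50 alcohol comes from (R)-propylene oxide by Brown crotyl- and allylboration (one Ipc antipode throughout) and a Z-selective Wittig reaction. Order of ring formation: only temporary epoxide and dithiane rings before ring A in the key step.

Key step: step 43

Remark: read from the SMILES, the target is (2Z,4Z,20Z,38Z) with 7S,9R,11S,13R,15S,17R,18R,19S,23R,27R,31R,41S,42S,43R,49R (all-anti C7–C17 polyol, 17,18-anti/18,19-syn, all-syn 1,5-triol C23/C27/C31, syn,syn triad C41–C43). Locants below are those of the macrolide (C1 = lactone carbonyl, C41 = lactone carbinol carbon, side chain C42–C50), and "target configuration" means the spatial arrangement of the target at that carbon.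

## Route

Step 1
Reactants: 1 but-3-en-1-ol
Product: 2 1-[(but-3-en-1-yloxy)methyl]-4-methoxybenzene
Conditions: NaH, PMBCl, Bu4NI (cat.), THF/DMF, 0 °C → rt
Reagents that add atoms: 4-methoxybenzyl chloride, COc1ccc(CCl)cc1
Why: Williamson etherification of the primary alkoxide should install the PMB ether cleanly, and no stereocentre is involved.

Step 2
Reactants: 2 1-[(but-3-en-1-yloxy)methyl]-4-methoxybenzene
Product: 3 rac-2-[2-(4-methoxybenzyloxy)ethyl]oxirane
Conditions: mCPBA, NaHCO3, CH2Cl2, 0 °C → rt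
Reagents that add atoms: 3-chloroperoxybenzoic acid, OOC(=O)c1cccc(Cl)c1
Why: Prilezhaev epoxidation of the isolated terminal alkene should give the racemic epoxide needed for the resolution.

Step 3
Reactants: 3 rac-2-[2-(4-methoxybenzyloxy)ethyl]oxirane
Product: 4 (S)-2-[2-(4-methoxybenzyloxy)ethyl]oxirane
Conditions: (S,S)-(salen)Co(OAc) (0.5 mol %, salen = N,N'-bis(3,5-di-tert-butylsalicylidene)cyclohexane-1,2-diamine dianion), H2O (0.55 equiv), THF, 0 °C → rt
Reagents that add atoms: none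
Why: Jacobsen hydrolytic kinetic resolution should hydrolyse the (R)-epoxide selectively and leave (S)-4, whose stereocentre later becomes C7 and C23.

Step 4
Reactants: 1 but-3-en-1-ol
Product: 5 (but-3-en-1-yloxy)(tert-butyl)dimethylsilane
Conditions: TBSCl, imidazole, DMF, rt
Reagents that add atoms: tert-butyldimethylsilyl chloride, CC(C)(C)[Si](C)(C)Cl
Why: Standard imidazole-mediated silylation of a primary alcohol.

Step 5
Reactants: 5 (but-3-en-1-yloxy)(tert-butyl)dimethylsilane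
Product: 6 rac-tert-butyldimethyl[2-(oxiran-2-yl)ethoxy]silane
Conditions: mCPBA, NaHCO3, CH2Cl2, 0 °C → rt
Reagents that add atoms: 3-chloroperoxybenzoic acid, OOC(=O)c1cccc(Cl)c1
Why: Prilezhaev epoxidation of the terminal alkene should give the racemic epoxide for the resolution.

Step 6
Reactants: 6 rac-tert-butyldimethyl[2-(oxiran-2-yl)ethoxy]silane
Product: 7 (R)-tert-butyldimethyl[2-(oxiran-2-yl)ethoxy]silane
Conditions: (R,R)-(salen)Co(OAc) (0.5 mol %), H2O (0.55 equiv), THF, 0 °C → rt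
Reagents that add atoms: none
Why: Jacobsen hydrolytic kinetic resolution with the enantiomeric catalyst should remove the (S)-epoxide as its diol and leave (R)-7, whose stereocentre later becomes C15 and C31.

Step 7
Reactants: 8 2-(tert-butyldimethylsilyl)-1,3-dithiane; 4 (S)-2-[2-(4-methoxybenzyloxy)ethyl]oxirane; 9 (S)-epichlorohydrin
Product: 12 epoxy dithiane C5–C12, via PMB-side lithium alkoxide 10 (not isolated), via PMB-side silyl-migrated lithiodithiane 11 (not isolated)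
Conditions: 8, tBuLi, Et2O, −78 → −45 °C; 4, −78 → −25 °C; then 9, HMPA/THF, −78 °C → rt
Reagents that add atoms: none
Why: Anion-relay linchpin coupling: lithiated 8 opens 4 at its CH2 terminus, HMPA triggers the 1,4-Brook rearrangement, and the new dithiane anion opens 9 at the epoxide CH2 before the chlorohydrin alkoxide recloses to the terminal epoxide; because only CH2 carbons are attacked, both stereocentres are carried over unchanged from 4 and 9.

Step 8
Reactants: 8 2-(tert-butyldimethylsilyl)-1,3-dithiane; 7 (R)-tert-butyldimethyl[2-(oxiran-2-yl)ethoxy]silane; 12 epoxy dithiane C5–C12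
Product: 15 common C13 bis-dithiane alcohol, via TBS-side lithium alkoxide 13 (not isolated), via TBS-side silyl-migrated lithiodithiane 14 (not isolated)
Conditions: 8, tBuLi, Et2O, −78 → −45 °C; 7, −78 → −25 °C; then 12, HMPA/THF, −78 → 0 °C; aq. NH4Cl
Reagents that add atoms: none
Why: The second anion-relay linchpin coupling (epoxide opening, 1,4-Brook rearrangement, opening of epoxide 12 at its CH2) should assemble the 13-carbon chain with three carbinol centres, all inherited from 4, 9 and 7, and leave only the central hydroxyl free.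

Step 9
Reactants: 15 common C13 bis-dithiane alcohol
Product: 16 O-TBS ether of 15 (C21–C33 reading, O27 silylated)
Conditions: TBSOTf, 2,6-lutidine, CH2Cl2, −78 → 0 °C
Reagents that add atoms: tert-butyldimethylsilyl triflate, CC(C)(C)[Si](C)(C)OS(=O)(=O)C(F)(F)F
Why: Silyl triflate silylation of the hindered secondary alcohol; dithianes and the PMB ether tolerate the conditions.

Step 10
Reactants: 16 O-TBS ether of 15
Product: 17 C21–C33 tridecane with 21-OPMB and 23,27,31,33-tetrakis-OTBS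
Conditions: Raney Ni (W-2), EtOH, rt → 60 °C
Reagents that add atoms: none
Why: Mozingo-type reductive desulfurisation should turn both dithiane carbons (C25, C29) into methylenes, giving the all-syn 1,5-triol pattern, while silyl and PMB ethers survive this grade of nickel.

Step 11
Reactants: 17 C21–C33 tridecane with 21-OPMB and 23,27,31,33-tetrakis-OTBS
Product: 18 C21 primary alcohol
Conditions: DDQ, CH2Cl2/pH 7 buffer (10:1), 0 °C
Reagents that add atoms: none
Why: Oxidative cleavage of the PMB ether by DDQ (hydride abstraction, hydrolysis of the oxocarbenium ion) leaves the silyl ethers untouched.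

Step 12
Reactants: 18 C21 primary alcohol
Product: 19 C21 aldehyde
Conditions: Dess–Martin periodinane, NaHCO3, CH2Cl2, 0 °C → rt
Reagents that add atoms: none
Why: Buffered Dess–Martin oxidation should give the β-silyloxy aldehyde without elimination.

Step 13
Reactants: 19 C21 aldehyde; 20 ethyltriphenylphosphonium iodide
Product: 21 C20–C33 (Z)-vinyl iodide
Conditions: 20, nBuLi, THF, rt; I2, −78 °C; NaHMDS, −20 °C; then 19, −78 °C → rt
Reagents that add atoms: iodine, II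
Why: Stork–Zhao olefination: the α-iodo ylide should add to the aldehyde under kinetic control to give the (Z)-2-iodoalk-2-ene (iodine cis to C22), which is the geometry required for C20=C21.

Step 14
Reactants: 15 common C13 bis-dithiane alcohol
Product: 22 C5–C17 hydroxy diketone (9,13-dioxo, 11-OH)
Conditions: MeI, CaCO3, MeCN/H2O (9:1), 45 °C
Reagents that add atoms: water, O
Why: Dithiane hydrolysis by S-methylation and hydrolysis of the sulfonium intermediates under neutral buffering should unmask both ketones without β-elimination of the silyloxy groups.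

Step 15
Reactants: 22 C5–C17 hydroxy diketone
Product: 23 C5–C17 all-anti 9,11,13-triol
Conditions: Me4NBH(OAc)3, MeCN/AcOH (1:1), −30 °C
Reagents that add atoms: none
Why: Evans–Saksena reduction: the C11 hydroxyl binds the acetoxyborohydride and delivers hydride intramolecularly to each β-ketone through a chair transition state, which should set C9 and C13 anti to C11 in one operation.

Step 16
Reactants: 23 C5–C17 all-anti 9,11,13-triol
Product: 24 C5–C17 hexakis-TBS ether with 5-OPMB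
Conditions: TBSOTf (excess), 2,6-lutidine, CH2Cl2, 0 °C → rt
Reagents that add atoms: tert-butyldimethylsilyl triflate, CC(C)(C)[Si](C)(C)OS(=O)(=O)C(F)(F)F
Why: Exhaustive silyl triflate silylation of the three secondary hydroxyls.

Step 17
Reactants: 24 C5–C17 hexakis-TBS ether with 5-OPMB
Product: 25 C17 primary alcohol
Conditions: HF·pyridine, pyridine, THF, 0 °C
Reagents that add atoms: none
Why: Buffered HF·pyridine cleaves the unhindered primary TBS ether much faster than the five secondary ones.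

Step 18
Reactants: 25 C17 primary alcohol
Product: 26 C17 aldehyde
Conditions: Dess–Martin periodinane, NaHCO3, CH2Cl2, 0 °C → rt
Reagents that add atoms: none
Why: Buffered Dess–Martin oxidation to the β-silyloxy aldehyde.

Step 19
Reactants: 26 C17 aldehyde; 27 trans-but-2-ene
Product: 28 C5–C19 anti-homoallylic alcohol (17-OH, 18-Me, vinyl)
Conditions: 27, KOtBu, nBuLi, THF, −78 → −45 °C; (−)-Ipc2BOMe, −78 °C; BF3·OEt2; then 26, −78 °C; NaOH, H2O2
Reagents that add atoms: none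
Why: Brown crotylboration: the (E)-crotylborane reacts through a chair Zimmerman–Traxler transition state to give the 17,18-anti relationship, and the isopinocampheyl groups from (+)-α-pinene select the aldehyde face that sets C17 anti to C15 (reagent control).

Step 20
Reactants: 28 C5–C19 anti-homoallylic alcohol
Product: 29 17-O-TBS ether of 28
Conditions: TBSOTf, 2,6-lutidine, CH2Cl2, −78 → 0 °C
Reagents that add atoms: tert-butyldimethylsilyl triflate, CC(C)(C)[Si](C)(C)OS(=O)(=O)C(F)(F)F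
Why: Silyl triflate silylation of the hindered secondary alcohol.

Step 21
Reactants: 29 17-O-TBS ether of 28
Product: 30 C5–C19 aldehyde
Conditions: OsO4 (2 mol %), NaIO4, 2,6-lutidine, dioxane/H2O (3:1), rt
Reagents that add atoms: sodium periodate, [Na+].[O-]I(=O)(=O)=O
Why: Lemieux–Johnson cleavage of the only alkene gives the α-methyl aldehyde without exposing the electron-rich PMB ring to ozone; lutidine buffering should prevent epimerisation at C18.

Step 22
Reactants: 21 C20–C33 (Z)-vinyl iodide; 30 C5–C19 aldehyde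
Product: 32 C5–C33 allylic alcohol (19-OH), via C20 vinyllithium 31 (not isolated)
Conditions: 21, tBuLi (2.1 equiv), Et2O, −78 °C; then 30, −78 °C; aq. NH4Cl
Reagents that add atoms: none
Why: Felkin–Anh addition of the configurationally stable (Z)-alkenyllithium to the α-methyl aldehyde; in the 17,18-anti aldehyde the Felkin and the 1,3-anti (β-silyloxy) preferences reinforce each other, which should favour the 18,19-syn/17,19-anti alcohol with C19 as in the target.

Step 23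
Reactants: 32 C5–C33 allylic alcohol
Product: 33 19-O-TBS ether of 32
Conditions: TBSOTf, 2,6-lutidine, CH2Cl2, 0 °C → rt
Reagents that add atoms: tert-butyldimethylsilyl triflate, CC(C)(C)[Si](C)(C)OS(=O)(=O)C(F)(F)F
Why: Silyl triflate silylation of the hindered allylic alcohol.

Step 24
Reactants: 33 19-O-TBS ether of 32
Product: 34 C33 primary alcohol
Conditions: HF·pyridine, pyridine, THF, 0 °C
Reagents that add atoms: none
Why: Buffered HF·pyridine removes the single primary TBS ether selectively in the presence of ten secondary ones.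

Step 25
Reactants: 34 C33 primary alcohol
Product: 35 C33 primary bromide
Conditions: CBr4, PPh3, 2,6-lutidine, CH2Cl2, 0 °C
Reagents that add atoms: carbon tetrabromide, BrC(Br)(Br)Br
Why: Appel bromination of the unhindered primary alcohol under buffered conditions.

Step 26
Reactants: 35 C33 primary bromide
Product: 36 C5 primary alcohol
Conditions: DDQ, CH2Cl2/pH 7 buffer (10:1), 0 °C
Reagents that add atoms: none
Why: Oxidative PMB cleavage; the allylic silyl ether, the trisubstituted alkene and the alkyl bromide are inert to DDQ.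

Step 27
Reactants: 36 C5 primary alcohol
Product: 37 C5 aldehyde
Conditions: Dess–Martin periodinane, NaHCO3, CH2Cl2, 0 °C → rt
Reagents that add atoms: none
Why: Buffered Dess–Martin oxidation to the β-silyloxy aldehyde.

Step 28
Reactants: 37 C5 aldehyde; 20 ethyltriphenylphosphonium iodide
Product: 38 C4–C33 (Z)-vinyl iodide
Conditions: 20, nBuLi, THF, rt; I2, −78 °C; NaHMDS, −20 °C; then 37, −78 °C → rt
Reagents that add atoms: iodine, II
Why: A second Stork–Zhao olefination should give the (Z)-2-iodoalk-2-ene with iodine cis to C6 (the C4=C5 geometry of the target); at −78 °C the ylide adds to the aldehyde far faster than it can alkylate the primary bromide.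

Step 29
Reactants: 38 C4–C33 (Z)-vinyl iodide
Product: 39 C4–C33 (Z)-vinyl trimethylstannane
Conditions: Me3SnSnMe3, Pd(PPh3)4 (5 mol %), iPr2NEt, toluene, 80 °C
Reagents that add atoms: hexamethylditin, C[Sn](C)(C)[Sn](C)(C)C
Why: Palladium-catalysed stannylation of the vinyl iodide (oxidative addition, Sn–Sn transmetalation, reductive elimination) proceeds with retention of geometry, and the unactivated alkyl bromide does not react with Pd(PPh3)4.

Step 30
Reactants: 40 6-bromohex-1-ene; 41 (R)-propylene oxide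
Product: 42 (R)-non-8-en-2-ol
Conditions: 40, Mg, THF; then CuI (10 mol %), 41, −30 → 0 °C; aq. NH4Cl
Reagents that add atoms: none
Why: Copper-catalysed Grignard opening of the epoxide at its CH2 terminus leaves the C49 stereocentre of the chiral-pool epoxide untouched.

Step 31
Reactants: 42 (R)-non-8-en-2-ol
Product: 43 (R)-tert-butyldimethyl(non-8-en-2-yloxy)silane
Conditions: TBSCl, imidazole, DMF, rt
Reagents that add atoms: tert-butyldimethylsilyl chloride, CC(C)(C)[Si](C)(C)Cl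
Why: Standard silylation of the secondary alcohol.

Step 32
Reactants: 43 (R)-tert-butyldimethyl(non-8-en-2-yloxy)silane
Product: 44 (R)-7-(tert-butyldimethylsilyloxy)octanal
Conditions: O3, CH2Cl2, −78 °C; then PPh3, → rt
Reagents that add atoms: ozone, [O-][O+]=O
Why: Ozonolysis with reductive work-up cleaves the only alkene to the C43 aldehyde.

Step 33
Reactants: 44 (R)-7-(tert-butyldimethylsilyloxy)octanal; 45 cis-but-2-ene
Product: 46 (3R,4R,10R)-10-(tert-butyldimethylsilyloxy)-3-methylundec-1-en-4-ol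
Conditions: 45, KOtBu, nBuLi, THF, −78 → −45 °C; (−)-Ipc2BOMe, −78 °C; BF3·OEt2; then 44, −78 °C; NaOH, H2O2
Reagents that add atoms: none
Why: Brown crotylboration: the (Z)-crotylborane gives the 42,43-syn relationship through the chair transition state, and the same Ipc antipode as in step 19 sets the absolute configuration at C43.

Step 34
Reactants: 46 (3R,4R,10R)-10-(tert-butyldimethylsilyloxy)-3-methylundec-1-en-4-ol
Product: 47 (3R,4R,10R)-4,10-bis(tert-butyldimethylsilyloxy)-3-methylundec-1-ene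
Conditions: TBSOTf, 2,6-lutidine, CH2Cl2, −78 → 0 °C
Reagents that add atoms: tert-butyldimethylsilyl triflate, CC(C)(C)[Si](C)(C)OS(=O)(=O)C(F)(F)F
Why: Silyl triflate silylation of the secondary alcohol.

Step 35
Reactants: 47 (3R,4R,10R)-4,10-bis(tert-butyldimethylsilyloxy)-3-methylundec-1-ene
Product: 48 (2S,3R,9R)-3,9-bis(tert-butyldimethylsilyloxy)-2-methyldecanal
Conditions: O3, CH2Cl2, −78 °C; then PPh3, → rt
Reagents that add atoms: ozone, [O-][O+]=O
Why: Ozonolysis with reductive work-up gives the C41 aldehyde, used crude to avoid epimerisation at C42.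

Step 36
Reactants: 48 (2S,3R,9R)-3,9-bis(tert-butyldimethylsilyloxy)-2-methyldecanal; 49 allylmagnesium bromide
Product: 50 (4S,5R,6R,12R)-6,12-bis(tert-butyldimethylsilyloxy)-5-methyltridec-1-en-4-ol
Conditions: (−)-Ipc2BOMe, 49, Et2O, 0 °C → rt; then 48, −78 °C; NaOH, H2O2
Reagents that add atoms: none
Why: Brown allylboration under reagent control (same Ipc antipode), reinforced by the Felkin preference of the α-methyl aldehyde, should give the 41,42-syn alcohol and complete the syn,syn triad C41–C43.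

Step 37
Reactants: 50 (4S,5R,6R,12R)-6,12-bis(tert-butyldimethylsilyloxy)-5-methyltridec-1-en-4-ol
Product: 51 4-O-triethylsilyl ether of 50
Conditions: TESOTf, 2,6-lutidine, CH2Cl2, −78 °C
Reagents that add atoms: triethylsilyl triflate, CC[Si](CC)(CC)OS(=O)(=O)C(F)(F)F
Why: Silylation with a group that can later be removed selectively next to TBS ethers.

Step 38
Reactants: 51 4-O-triethylsilyl ether of 50
Product: 52 C39–C50 aldehyde
Conditions: O3, CH2Cl2, −78 °C; then PPh3, → rt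
Reagents that add atoms: ozone, [O-][O+]=O
Why: Ozonolysis with reductive work-up cleaves the only alkene to the C39 aldehyde.

Step 39
Reactants: 52 C39–C50 aldehyde; 53 (pent-4-en-1-yl)triphenylphosphonium bromide
Product: 54 C34–C50 (Z)-diene with 41-OTES
Conditions: 53, NaHMDS, THF, 0 °C; then 52, −78 °C → rt
Reagents that add atoms: none
Why: Wittig reaction of the non-stabilised ylide under lithium-free conditions should give the (Z)-C38=C39 alkene and at the same time bring in the terminal vinyl group C34=C35.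

Step 40
Reactants: 54 C34–C50 (Z)-diene with 41-OTES
Product: 55 C34–C50 dienol (41-OH)
Conditions: PPTS, MeOH/CH2Cl2, 0 °C
Reagents that add atoms: none
Why: Mild acid methanolysis removes the secondary TES ether much faster than the two secondary TBS ethers.

Step 41
Reactants: 55 C34–C50 dienol; 56 (Z)-3-iodoacrylic acid
Product: 57 (Z)-3-iodoacrylate of 55
Conditions: 56, DCC, DMAP (cat.), CH2Cl2, −20 → 0 °C
Reagents that add atoms: none
Why: Steglich esterification at low temperature with substoichiometric DMAP should acylate the C41 hydroxyl with retention at C41 and without Z→E isomerisation of the iodoacrylate.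

Step 42
Reactants: 39 C4–C33 (Z)-vinyl trimethylstannane; 57 (Z)-3-iodoacrylate of 55
Product: 58 seco ester (C33 bromide, C34=C35 vinyl)
Conditions: Pd2(dba)3 (10 mol %), AsPh3 (40 mol %), CuI (20 mol %), NMP, rt → 40 °C
Reagents that add atoms: none
Why: Stille coupling forms C3–C4 with retention of both alkene geometries, giving the (2Z,4Z)-dienoate directly; the alkyl bromide and the unactivated alkenes do not react with zerovalent palladium bearing a triarylarsine.

Step 43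
Reactants: 58 seco ester (C33 bromide, C34=C35 vinyl)
Product: 60 fully silylated macrolactone, via B-alkyl-9-BBN seco ester 59 (not isolated)
Conditions: 9-BBN dimer (0.65 equiv), THF, 0 °C → rt; then syringe-pump addition (12 h) to Pd(OAc)2 (20 mol %), PCy3 (40 mol %), K3PO4·H2O (3 equiv), THF, rt → 40 °C, final 1 mM
Reagents that add atoms: none
Why: Proposed new method: 9-BBN adds anti-Markovnikov to the only monosubstituted alkene of 58 (C34=C35), and the B-alkyl-9-BBN 59 is fed slowly to Pd(OAc)2/PCy3/K3PO4·H2O, where zerovalent palladium inserts into the primary C33–Br bond by SN2-type oxidative addition, the hydroxide-activated borate transfers the C34 alkyl group to divalent palladium, and reductive elimination forges the C33–C34 sp3–sp3 bond. The closest known reactions are the intermolecular Pd/PCy3-catalysed Suzuki–Miyaura coupling of primary alkyl bromides bearing β-hydrogens with B-alkyl-9-BBN reagents at room temperature and the B-alkyl Suzuki macrocyclisations onto vinyl halides, whereas an alkyl–alkyl variant that closes a macrocycle has not been documented. Ring A, the 42-membered lactone, is closed end to end by intramolecular transmetalation within an ω-borylalkyl palladium bromide followed by reductive elimination from the large palladacycle, under pseudo-high dilution. No stereocentre is created, since both carbons are unsubstituted methylenes, so the C31 and C41 centres and all four Z-alkenes remain untouched. The step needs chemoselective hydroboration (secured by the large rate gap for 9-BBN between the terminal vinyl group and the Z-disubstituted C38=C39, the trisubstituted C20=C21 and the conjugated dienoate), cyclisation over oligomerisation (slow addition, 1 mM) and transmetalation over β-hydride elimination (bulky, electron-rich PCy3). The bromide is placed on C33 so that the alkylpalladium has no alkene within reach, whereas a bromide on C34 would sit five atoms from C38=C39.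

Step 44
Reactants: 60 fully silylated macrolactone
Product: 61 target macrolide CNP0392687.2
Conditions: HF·pyridine, pyridine, THF, 0 °C → rt
Reagents that add atoms: none
Why: Buffered fluoride-mediated global desilylation should remove all twelve secondary TBS ethers without acid- or base-induced isomerisation of the (2Z,4Z)-dienoate or translactonisation, and give the target.

## Compound list

1 | but-3-en-1-ol | C=CCCO | starting material
2 | 1-[(but-3-en-1-yloxy)methyl]-4-methoxybenzene | COc1ccc(cc1)COCCC=C | intermediate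
3 | rac-2-[2-(4-methoxybenzyloxy)ethyl]oxirane | COc1ccc(cc1)COCCC1CO1 | intermediate
4 | (S)-2-[2-(4-methoxybenzyloxy)ethyl]oxirane | COc1ccc(cc1)COCC[C@H]1CO1 | intermediate
5 | (but-3-en-1-yloxy)(tert-butyl)dimethylsilane | C=CCCO[Si](C)(C)C(C)(C)C | intermediate
6 | rac-tert-butyldimethyl[2-(oxiran-2-yl)ethoxy]silane | C1OC1CCO[Si](C)(C)C(C)(C)C | intermediate
7 | (R)-tert-butyldimethyl[2-(oxiran-2-yl)ethoxy]silane | C1[C@H](O1)CCO[Si](C)(C)C(C)(C)C | intermediate
8 | 2-(tert-butyldimethylsilyl)-1,3-dithiane | CC(C)(C)[Si](C)(C)C1SCCCS1 | starting material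
9 | (S)-epichlorohydrin, (S)-2-(chloromethyl)oxirane | ClC[C@@H]1CO1 | starting material
10 | PMB-side lithium alkoxide: lithium (S)-1-[2-(tert-butyldimethylsilyl)-1,3-dithian-2-yl]-4-(4-methoxybenzyloxy)butan-2-olate | COc1ccc(cc1)COCC[C@H](O[Li])CC1(SCCCS1)[Si](C)(C)C(C)(C)C | intermediate
11 | PMB-side silyl-migrated lithiodithiane: 2-lithio-2-[(S)-2-(tert-butyldimethylsilyloxy)-4-(4-methoxybenzyloxy)butyl]-1,3-dithiane | COc1ccc(cc1)COCC[C@H](O[Si](C)(C)C(C)(C)C)CC1([Li])SCCCS1 | intermediate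
12 | epoxy dithiane C5–C12 (equally C21–C28): (S)-2-({2-[(S)-2-(tert-butyldimethylsilyloxy)-4-(4-methoxybenzyloxy)butyl]-1,3-dithian-2-yl}methyl)oxirane | COc1ccc(cc1)COCC[C@H](O[Si](C)(C)C(C)(C)C)CC1(SCCCS1)C[C@H]1CO1 | intermediate
13 | TBS-side lithium alkoxide: lithium (R)-4-(tert-butyldimethylsilyloxy)-1-[2-(tert-butyldimethylsilyl)-1,3-dithian-2-yl]butan-2-olate | CC(C)(C)[Si](C)(C)C1(SCCCS1)C[C@H](O[Li])CCO[Si](C)(C)C(C)(C)C | intermediate
14 | TBS-side silyl-migrated lithiodithiane: 2-lithio-2-[(R)-2,4-bis(tert-butyldimethylsilyloxy)butyl]-1,3-dithiane | [Li]C1(SCCCS1)C[C@H](O[Si](C)(C)C(C)(C)C)CCO[Si](C)(C)C(C)(C)C | intermediate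
15 | common C13 bis-dithiane alcohol (read as C5–C17 or as C21–C33): unbranched 13-carbon chain with 4-methoxybenzyloxy on carbon 1, OTBS on carbons 3, 11 and 13, OH on carbon 7 and 1,3-dithiane-2,2-diyl at carbons 5 and 9; carbinol carbons 3, 7, 11 have the target configuration of C7, C11, C15 (= C23, C27, C31) | COc1ccc(cc1)COCC[C@H](O[Si](C)(C)C(C)(C)C)CC1(SCCCS1)C[C@H](O)CC1(SCCCS1)C[C@H](O[Si](C)(C)C(C)(C)C)CCO[Si](C)(C)C(C)(C)C | intermediate
16 | O-TBS ether of 15 (C21–C33 reading: 21-OPMB, 23,27,31,33-tetrakis-OTBS, dithianes at C25 and C29) | COc1ccc(cc1)COCC[C@H](O[Si](C)(C)C(C)(C)C)CC1(SCCCS1)C[C@H](O[Si](C)(C)C(C)(C)C)CC1(SCCCS1)C[C@H](O[Si](C)(C)C(C)(C)C)CCO[Si](C)(C)C(C)(C)C | intermediate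
17 | C21–C33 tridecane with 21-(4-methoxybenzyloxy) and 23,27,31,33-tetrakis(tert-butyldimethylsilyloxy); target configuration at C23, C27, C31 | COc1ccc(cc1)COCC[C@H](O[Si](C)(C)C(C)(C)C)CCC[C@H](O[Si](C)(C)C(C)(C)C)CCC[C@H](O[Si](C)(C)C(C)(C)C)CCO[Si](C)(C)C(C)(C)C | intermediate
18 | C21 primary alcohol: C21–C33 chain, 21-OH, 23,27,31,33-tetrakis-OTBS, target configuration at C23, C27, C31 | OCC[C@H](O[Si](C)(C)C(C)(C)C)CCC[C@H](O[Si](C)(C)C(C)(C)C)CCC[C@H](O[Si](C)(C)C(C)(C)C)CCO[Si](C)(C)C(C)(C)C | intermediate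
19 | C21 aldehyde: C21–C33 chain, 21-oxo, 23,27,31,33-tetrakis-OTBS | O=CC[C@H](O[Si](C)(C)C(C)(C)C)CCC[C@H](O[Si](C)(C)C(C)(C)C)CCC[C@H](O[Si](C)(C)C(C)(C)C)CCO[Si](C)(C)C(C)(C)C | intermediate
20 | ethyltriphenylphosphonium iodide | CC[P+](c1ccccc1)(c1ccccc1)c1ccccc1.[I-] | starting material
21 | C20–C33 (Z)-vinyl iodide: iodine and methyl on C20, C20=C21 with iodine cis to C22, 23,27,31,33-tetrakis-OTBS | I/C(C)=C\C[C@H](O[Si](C)(C)C(C)(C)C)CCC[C@H](O[Si](C)(C)C(C)(C)C)CCC[C@H](O[Si](C)(C)C(C)(C)C)CCO[Si](C)(C)C(C)(C)C | intermediate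
22 | C5–C17 hydroxy diketone: 5-OPMB, 7,15,17-tris-OTBS, 9,13-dioxo, 11-OH; target configuration at C7, C11, C15 | COc1ccc(cc1)COCC[C@H](O[Si](C)(C)C(C)(C)C)CC(=O)C[C@H](O)CC(=O)C[C@H](O[Si](C)(C)C(C)(C)C)CCO[Si](C)(C)C(C)(C)C | intermediate
23 | C5–C17 all-anti triol: 5-OPMB, 7,15,17-tris-OTBS, 9,11,13-trihydroxy; target configuration at C7–C15 | COc1ccc(cc1)COCC[C@H](O[Si](C)(C)C(C)(C)C)C[C@@H](O)C[C@H](O)C[C@@H](O)C[C@H](O[Si](C)(C)C(C)(C)C)CCO[Si](C)(C)C(C)(C)C | intermediate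
24 | C5–C17 hexakis-TBS ether: 5-OPMB, 7,9,11,13,15,17-hexakis-OTBS | COc1ccc(cc1)COCC[C@H](O[Si](C)(C)C(C)(C)C)C[C@@H](O[Si](C)(C)C(C)(C)C)C[C@H](O[Si](C)(C)C(C)(C)C)C[C@@H](O[Si](C)(C)C(C)(C)C)C[C@H](O[Si](C)(C)C(C)(C)C)CCO[Si](C)(C)C(C)(C)C | intermediate
25 | C17 primary alcohol: 5-OPMB, 7,9,11,13,15-pentakis-OTBS, 17-OH | COc1ccc(cc1)COCC[C@H](O[Si](C)(C)C(C)(C)C)C[C@@H](O[Si](C)(C)C(C)(C)C)C[C@H](O[Si](C)(C)C(C)(C)C)C[C@@H](O[Si](C)(C)C(C)(C)C)C[C@H](O[Si](C)(C)C(C)(C)C)CCO | intermediate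
26 | C17 aldehyde: 5-OPMB, 7,9,11,13,15-pentakis-OTBS, 17-oxo | COc1ccc(cc1)COCC[C@H](O[Si](C)(C)C(C)(C)C)C[C@@H](O[Si](C)(C)C(C)(C)C)C[C@H](O[Si](C)(C)C(C)(C)C)C[C@@H](O[Si](C)(C)C(C)(C)C)C[C@H](O[Si](C)(C)C(C)(C)C)CC=O | intermediate
27 | trans-but-2-ene | C/C=C/C | starting material
28 | C5–C19 anti-homoallylic alcohol: 5-OPMB, 7,9,11,13,15-pentakis-OTBS, 17-OH, 18-methyl (17,18-anti), terminal vinyl CH=CH2 at C19; target configuration at C7–C18 | COc1ccc(cc1)COCC[C@H](O[Si](C)(C)C(C)(C)C)C[C@@H](O[Si](C)(C)C(C)(C)C)C[C@H](O[Si](C)(C)C(C)(C)C)C[C@@H](O[Si](C)(C)C(C)(C)C)C[C@H](O[Si](C)(C)C(C)(C)C)C[C@@H](O)[C@@H](C)C=C | intermediate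
29 | 17-O-TBS ether of 28 | COc1ccc(cc1)COCC[C@H](O[Si](C)(C)C(C)(C)C)C[C@@H](O[Si](C)(C)C(C)(C)C)C[C@H](O[Si](C)(C)C(C)(C)C)C[C@@H](O[Si](C)(C)C(C)(C)C)C[C@H](O[Si](C)(C)C(C)(C)C)C[C@@H](O[Si](C)(C)C(C)(C)C)[C@@H](C)C=C | intermediate
30 | C5–C19 aldehyde: 5-OPMB, 7,9,11,13,15,17-hexakis-OTBS, 18-methyl, 19-oxo | COc1ccc(cc1)COCC[C@H](O[Si](C)(C)C(C)(C)C)C[C@@H](O[Si](C)(C)C(C)(C)C)C[C@H](O[Si](C)(C)C(C)(C)C)C[C@@H](O[Si](C)(C)C(C)(C)C)C[C@H](O[Si](C)(C)C(C)(C)C)C[C@@H](O[Si](C)(C)C(C)(C)C)[C@@H](C)C=O | intermediate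
31 | C20 vinyllithium: 21 with lithium in place of iodine, (Z) geometry retained | [Li]/C(C)=C\C[C@H](O[Si](C)(C)C(C)(C)C)CCC[C@H](O[Si](C)(C)C(C)(C)C)CCC[C@H](O[Si](C)(C)C(C)(C)C)CCO[Si](C)(C)C(C)(C)C | intermediate
32 | C5–C33 allylic alcohol: 5-OPMB, 19-OH, 20-methyl, (20Z), 7,9,11,13,15,17,23,27,31,33-decakis-OTBS, 18-methyl; target configuration at all ten stereocentres C7–C31 | COc1ccc(cc1)COCC[C@H](O[Si](C)(C)C(C)(C)C)C[C@@H](O[Si](C)(C)C(C)(C)C)C[C@H](O[Si](C)(C)C(C)(C)C)C[C@@H](O[Si](C)(C)C(C)(C)C)C[C@H](O[Si](C)(C)C(C)(C)C)C[C@@H](O[Si](C)(C)C(C)(C)C)[C@@H](C)[C@H](O)/C(C)=C\C[C@H](O[Si](C)(C)C(C)(C)C)CCC[C@H](O[Si](C)(C)C(C)(C)C)CCC[C@H](O[Si](C)(C)C(C)(C)C)CCO[Si](C)(C)C(C)(C)C | intermediate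
33 | 19-O-TBS ether of 32 (eleven OTBS groups, 5-OPMB) | COc1ccc(cc1)COCC[C@H](O[Si](C)(C)C(C)(C)C)C[C@@H](O[Si](C)(C)C(C)(C)C)C[C@H](O[Si](C)(C)C(C)(C)C)C[C@@H](O[Si](C)(C)C(C)(C)C)C[C@H](O[Si](C)(C)C(C)(C)C)C[C@@H](O[Si](C)(C)C(C)(C)C)[C@@H](C)[C@H](O[Si](C)(C)C(C)(C)C)/C(C)=C\C[C@H](O[Si](C)(C)C(C)(C)C)CCC[C@H](O[Si](C)(C)C(C)(C)C)CCC[C@H](O[Si](C)(C)C(C)(C)C)CCO[Si](C)(C)C(C)(C)C | intermediate
34 | C33 primary alcohol: 33 with the C33 oxygen free (ten secondary OTBS, 5-OPMB) | COc1ccc(cc1)COCC[C@H](O[Si](C)(C)C(C)(C)C)C[C@@H](O[Si](C)(C)C(C)(C)C)C[C@H](O[Si](C)(C)C(C)(C)C)C[C@@H](O[Si](C)(C)C(C)(C)C)C[C@H](O[Si](C)(C)C(C)(C)C)C[C@@H](O[Si](C)(C)C(C)(C)C)[C@@H](C)[C@H](O[Si](C)(C)C(C)(C)C)/C(C)=C\C[C@H](O[Si](C)(C)C(C)(C)C)CCC[C@H](O[Si](C)(C)C(C)(C)C)CCC[C@H](O[Si](C)(C)C(C)(C)C)CCO | intermediate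
35 | C33 primary bromide: 34 with Br in place of the C33 hydroxyl | COc1ccc(cc1)COCC[C@H](O[Si](C)(C)C(C)(C)C)C[C@@H](O[Si](C)(C)C(C)(C)C)C[C@H](O[Si](C)(C)C(C)(C)C)C[C@@H](O[Si](C)(C)C(C)(C)C)C[C@H](O[Si](C)(C)C(C)(C)C)C[C@@H](O[Si](C)(C)C(C)(C)C)[C@@H](C)[C@H](O[Si](C)(C)C(C)(C)C)/C(C)=C\C[C@H](O[Si](C)(C)C(C)(C)C)CCC[C@H](O[Si](C)(C)C(C)(C)C)CCC[C@H](O[Si](C)(C)C(C)(C)C)CCBr | intermediate
36 | C5 primary alcohol: 35 without the PMB group | OCC[C@H](O[Si](C)(C)C(C)(C)C)C[C@@H](O[Si](C)(C)C(C)(C)C)C[C@H](O[Si](C)(C)C(C)(C)C)C[C@@H](O[Si](C)(C)C(C)(C)C)C[C@H](O[Si](C)(C)C(C)(C)C)C[C@@H](O[Si](C)(C)C(C)(C)C)[C@@H](C)[C@H](O[Si](C)(C)C(C)(C)C)/C(C)=C\C[C@H](O[Si](C)(C)C(C)(C)C)CCC[C@H](O[Si](C)(C)C(C)(C)C)CCC[C@H](O[Si](C)(C)C(C)(C)C)CCBr | intermediate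
37 | C5 aldehyde: C5–C33 chain, 5-oxo, 33-bromo, ten secondary OTBS, (20Z) | O=CC[C@H](O[Si](C)(C)C(C)(C)C)C[C@@H](O[Si](C)(C)C(C)(C)C)C[C@H](O[Si](C)(C)C(C)(C)C)C[C@@H](O[Si](C)(C)C(C)(C)C)C[C@H](O[Si](C)(C)C(C)(C)C)C[C@@H](O[Si](C)(C)C(C)(C)C)[C@@H](C)[C@H](O[Si](C)(C)C(C)(C)C)/C(C)=C\C[C@H](O[Si](C)(C)C(C)(C)C)CCC[C@H](O[Si](C)(C)C(C)(C)C)CCC[C@H](O[Si](C)(C)C(C)(C)C)CCBr | intermediate
38 | C4–C33 (Z)-vinyl iodide: iodine and methyl on C4, C4=C5 with iodine cis to C6, (20Z), 33-bromo, ten secondary OTBS | I/C(C)=C\C[C@H](O[Si](C)(C)C(C)(C)C)C[C@@H](O[Si](C)(C)C(C)(C)C)C[C@H](O[Si](C)(C)C(C)(C)C)C[C@@H](O[Si](C)(C)C(C)(C)C)C[C@H](O[Si](C)(C)C(C)(C)C)C[C@@H](O[Si](C)(C)C(C)(C)C)[C@@H](C)[C@H](O[Si](C)(C)C(C)(C)C)/C(C)=C\C[C@H](O[Si](C)(C)C(C)(C)C)CCC[C@H](O[Si](C)(C)C(C)(C)C)CCC[C@H](O[Si](C)(C)C(C)(C)C)CCBr | intermediate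
39 | C4–C33 (Z)-vinyl trimethylstannane: 38 with SnMe3 in place of iodine (tin cis to C6) | C[Sn](C)(C)/C(C)=C\C[C@H](O[Si](C)(C)C(C)(C)C)C[C@@H](O[Si](C)(C)C(C)(C)C)C[C@H](O[Si](C)(C)C(C)(C)C)C[C@@H](O[Si](C)(C)C(C)(C)C)C[C@H](O[Si](C)(C)C(C)(C)C)C[C@@H](O[Si](C)(C)C(C)(C)C)[C@@H](C)[C@H](O[Si](C)(C)C(C)(C)C)/C(C)=C\C[C@H](O[Si](C)(C)C(C)(C)C)CCC[C@H](O[Si](C)(C)C(C)(C)C)CCC[C@H](O[Si](C)(C)C(C)(C)C)CCBr | intermediate
40 | 6-bromohex-1-ene | BrCCCCC=C | starting material
41 | (R)-propylene oxide, (R)-2-methyloxirane | C[C@@H]1CO1 | starting material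
42 | (R)-non-8-en-2-ol | C=CCCCCC[C@@H](C)O | intermediate
43 | (R)-tert-butyldimethyl(non-8-en-2-yloxy)silane | C=CCCCCC[C@@H](C)O[Si](C)(C)C(C)(C)C | intermediate
44 | (R)-7-(tert-butyldimethylsilyloxy)octanal | O=CCCCCC[C@@H](C)O[Si](C)(C)C(C)(C)C | intermediate
45 | cis-but-2-ene | C/C=C\C | starting material
46 | (3R,4R,10R)-10-(tert-butyldimethylsilyloxy)-3-methylundec-1-en-4-ol (C42 methyl and C43 hydroxyl syn) | C=C[C@@H](C)[C@H](O)CCCCC[C@@H](C)O[Si](C)(C)C(C)(C)C | intermediate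
47 | (3R,4R,10R)-4,10-bis(tert-butyldimethylsilyloxy)-3-methylundec-1-ene | C=C[C@@H](C)[C@H](O[Si](C)(C)C(C)(C)C)CCCCC[C@@H](C)O[Si](C)(C)C(C)(C)C | intermediate
48 | (2S,3R,9R)-3,9-bis(tert-butyldimethylsilyloxy)-2-methyldecanal (C41 aldehyde) | O=C[C@@H](C)[C@H](O[Si](C)(C)C(C)(C)C)CCCCC[C@@H](C)O[Si](C)(C)C(C)(C)C | intermediate
49 | allylmagnesium bromide | C=CC[Mg]Br | starting material
50 | (4S,5R,6R,12R)-6,12-bis(tert-butyldimethylsilyloxy)-5-methyltridec-1-en-4-ol (C39–C50 plus one alkene carbon; syn,syn triad C41–C43) | C=CC[C@@H]([C@@H](C)[C@H](O[Si](C)(C)C(C)(C)C)CCCCC[C@@H](C)O[Si](C)(C)C(C)(C)C)O | intermediate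
51 | 4-O-triethylsilyl ether of 50 (41-OTES, 43,49-bis-OTBS) | C=CC[C@@H]([C@@H](C)[C@H](O[Si](C)(C)C(C)(C)C)CCCCC[C@@H](C)O[Si](C)(C)C(C)(C)C)O[Si](CC)(CC)CC | intermediate
52 | C39–C50 aldehyde: 39-oxo, 41-OTES, 42-methyl, 43,49-bis-OTBS; target configuration at C41, C42, C43, C49 | O=CC[C@@H]([C@@H](C)[C@H](O[Si](C)(C)C(C)(C)C)CCCCC[C@@H](C)O[Si](C)(C)C(C)(C)C)O[Si](CC)(CC)CC | intermediate
53 | (pent-4-en-1-yl)triphenylphosphonium bromide | C=CCCC[P+](c1ccccc1)(c1ccccc1)c1ccccc1.[Br-] | starting material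
54 | C34–C50 (Z)-diene: terminal vinyl C34=C35, (38Z)-alkene, 41-OTES, 42-methyl, 43,49-bis-OTBS | C=CCC/C=C\C[C@@H]([C@@H](C)[C@H](O[Si](C)(C)C(C)(C)C)CCCCC[C@@H](C)O[Si](C)(C)C(C)(C)C)O[Si](CC)(CC)CC | intermediate
55 | C34–C50 dienol: 54 with free 41-OH | C=CCC/C=C\C[C@@H]([C@@H](C)[C@H](O[Si](C)(C)C(C)(C)C)CCCCC[C@@H](C)O[Si](C)(C)C(C)(C)C)O | intermediate
56 | (Z)-3-iodoacrylic acid | OC(=O)/C=C\I | starting material
57 | (Z)-3-iodoacrylate of 55 (C1–C3 on O41) | C=CCC/C=C\C[C@@H]([C@@H](C)[C@H](O[Si](C)(C)C(C)(C)C)CCCCC[C@@H](C)O[Si](C)(C)C(C)(C)C)OC(=O)/C=C\I | intermediate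
58 | seco ester: C41 ester of the (2Z,4Z)-4-methyl-dienoic acid C1–C33 bearing 33-bromo, (20Z) and ten secondary OTBS, with the C34–C50 alcohol part (terminal vinyl C34=C35, 38Z, 43,49-bis-OTBS) | C=CCC/C=C\C[C@@H]([C@@H](C)[C@H](O[Si](C)(C)C(C)(C)C)CCCCC[C@@H](C)O[Si](C)(C)C(C)(C)C)OC(=O)/C=C\C(C)=C/C[C@H](O[Si](C)(C)C(C)(C)C)C[C@@H](O[Si](C)(C)C(C)(C)C)C[C@H](O[Si](C)(C)C(C)(C)C)C[C@@H](O[Si](C)(C)C(C)(C)C)C[C@H](O[Si](C)(C)C(C)(C)C)C[C@@H](O[Si](C)(C)C(C)(C)C)[C@@H](C)[C@H](O[Si](C)(C)C(C)(C)C)/C(C)=C\C[C@H](O[Si](C)(C)C(C)(C)C)CCC[C@H](O[Si](C)(C)C(C)(C)C)CCC[C@H](O[Si](C)(C)C(C)(C)C)CCBr | intermediate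
59 | B-alkyl-9-BBN seco ester: 58 with 9-borabicyclo[3.3.1]nonan-9-yl on C34 (C34=C35 hydroborated) | C1CCC2CCCC1B2CCCC/C=C\C[C@@H]([C@@H](C)[C@H](O[Si](C)(C)C(C)(C)C)CCCCC[C@@H](C)O[Si](C)(C)C(C)(C)C)OC(=O)/C=C\C(C)=C/C[C@H](O[Si](C)(C)C(C)(C)C)C[C@@H](O[Si](C)(C)C(C)(C)C)C[C@H](O[Si](C)(C)C(C)(C)C)C[C@@H](O[Si](C)(C)C(C)(C)C)C[C@H](O[Si](C)(C)C(C)(C)C)C[C@@H](O[Si](C)(C)C(C)(C)C)[C@@H](C)[C@H](O[Si](C)(C)C(C)(C)C)/C(C)=C\C[C@H](O[Si](C)(C)C(C)(C)C)CCC[C@H](O[Si](C)(C)C(C)(C)C)CCC[C@H](O[Si](C)(C)C(C)(C)C)CCBr | intermediate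
60 | fully silylated macrolactone: the target with all twelve hydroxyls (C7, C9, C11, C13, C15, C17, C19, C23, C27, C31, C43, C49) as TBS ethers | CC1=C/C[C@H](O[Si](C)(C)C(C)(C)C)C[C@@H](O[Si](C)(C)C(C)(C)C)C[C@H](O[Si](C)(C)C(C)(C)C)C[C@@H](O[Si](C)(C)C(C)(C)C)C[C@H](O[Si](C)(C)C(C)(C)C)C[C@@H](O[Si](C)(C)C(C)(C)C)[C@@H](C)[C@H](O[Si](C)(C)C(C)(C)C)/C(C)=C\C[C@H](O[Si](C)(C)C(C)(C)C)CCC[C@H](O[Si](C)(C)C(C)(C)C)CCC[C@H](O[Si](C)(C)C(C)(C)C)CCCCCC/C=C\C[C@@H]([C@@H](C)[C@H](O[Si](C)(C)C(C)(C)C)CCCCC[C@@H](C)O[Si](C)(C)C(C)(C)C)OC(=O)/C=C\1 | intermediate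
61 | target macrolide CNP0392687.2 | CC1=C/C[C@H](O)C[C@@H](O)C[C@H](O)C[C@@H](O)C[C@H](O)C[C@@H](O)[C@@H](C)[C@H](O)/C(C)=C\C[C@H](O)CCC[C@H](O)CCC[C@H](O)CCCCCC/C=C\C[C@@H]([C@@H](C)[C@H](O)CCCCC[C@@H](C)O)OC(=O)/C=C\1 | target

## Step count and risks

Total step count: 44. Longest linear sequence: 24 steps (steps 1–3, 7, 8, 14–29, 42–44, from but-3-en-1-ol).

Steps most likely to fail:

1. Step 43 (proposed new method). What may go wrong: intermolecular coupling leading to oligomers, β-hydride elimination or protodeboronation of the open-chain intermediates, and slow oxidative addition at the dilution needed for ring closure. Fallback with known chemistry: form the C33–C34 bond intermolecularly and close ring A at C3–C4 instead. It sets out from 39 and 54. Diene 54 is hydroborated with 9-BBN at its terminal alkene to the B-alkyl-9-BBN reagent F1. F1 is coupled with the primary bromide of 39 under Pd(OAc)2/PCy3/K3PO4·H2O in THF (the documented intermolecular alkyl–alkyl Suzuki–Miyaura coupling) to give the C4–C50 stannane F2. The TES ether is removed with buffered HF·pyridine to give the C41 alcohol F3. Steglich esterification with 56 gives the stannyl iodoacrylate F4. A Stille macrocyclisation (Pd2(dba)3, AsPh3, NMP, high dilution) closes the 42-membered ring and comes back to the route at 60.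

2. Step 22. What may go wrong: poor facial selectivity in the addition to the α-methyl aldehyde, and base-induced epimerisation of the aldehyde at C18 by the organolithium. Fallback: it sets out from 21 and 30 and joins them by a catalytic asymmetric Nozaki–Hiyama–Kishi coupling (CrCl2, NiCl2 cat., chiral sulfonamide ligand, Mn, TMSCl, THF). The non-basic organochromium species adds under ligand control instead of substrate control, and the route is rejoined at 32. This fallback makes no new compound (F0).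

3. Step 28. What may go wrong: erosion of the Z/E ratio and low conversion in the iodo-ylide addition to a hindered β-silyloxy aldehyde, with competing loss of the alkyl bromide. Fallback: it sets out from 37. Dibromo-olefination (CBr4, PPh3, 2,6-lutidine, CH2Cl2, 0 °C) gives the 1,1-dibromoalkene F5. A trans-selective palladium-catalysed Negishi monomethylation (Me2Zn, Pd(DPEphos)Cl2, THF) replaces the bromine trans to the chain and gives the (Z)-2-bromoalk-2-ene F6. Palladium-catalysed stannylation with hexamethylditin (Pd(PPh3)4, toluene, 100 °C) then comes back to the route at 39.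

Further compounds

F1 | step 43 | B-alkyl-9-BBN reagent from 54 (9-borabicyclo[3.3.1]nonan-9-yl on C34, 41-OTES) | C1CCC2CCCC1B2CCCC/C=C\C[C@@H]([C@@H](C)[C@H](O[Si](C)(C)C(C)(C)C)CCCCC[C@@H](C)O[Si](C)(C)C(C)(C)C)O[Si](CC)(CC)CC
F2 | step 43 | C4–C50 stannane: C33–C34 coupled chain with C4 SnMe3, 41-OTES and twelve secondary OTBS | C[Sn](C)(C)/C(C)=C\C[C@H](O[Si](C)(C)C(C)(C)C)C[C@@H](O[Si](C)(C)C(C)(C)C)C[C@H](O[Si](C)(C)C(C)(C)C)C[C@@H](O[Si](C)(C)C(C)(C)C)C[C@H](O[Si](C)(C)C(C)(C)C)C[C@@H](O[Si](C)(C)C(C)(C)C)[C@@H](C)[C@H](O[Si](C)(C)C(C)(C)C)/C(C)=C\C[C@H](O[Si](C)(C)C(C)(C)C)CCC[C@H](O[Si](C)(C)C(C)(C)C)CCC[C@H](O[Si](C)(C)C(C)(C)C)CCCCCC/C=C\C[C@@H]([C@@H](C)[C@H](O[Si](C)(C)C(C)(C)C)CCCCC[C@@H](C)O[Si](C)(C)C(C)(C)C)O[Si](CC)(CC)CC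
F3 | step 43 | C41 alcohol of F2 | C[Sn](C)(C)/C(C)=C\C[C@H](O[Si](C)(C)C(C)(C)C)C[C@@H](O[Si](C)(C)C(C)(C)C)C[C@H](O[Si](C)(C)C(C)(C)C)C[C@@H](O[Si](C)(C)C(C)(C)C)C[C@H](O[Si](C)(C)C(C)(C)C)C[C@@H](O[Si](C)(C)C(C)(C)C)[C@@H](C)[C@H](O[Si](C)(C)C(C)(C)C)/C(C)=C\C[C@H](O[Si](C)(C)C(C)(C)C)CCC[C@H](O[Si](C)(C)C(C)(C)C)CCC[C@H](O[Si](C)(C)C(C)(C)C)CCCCCC/C=C\C[C@@H]([C@@H](C)[C@H](O[Si](C)(C)C(C)(C)C)CCCCC[C@@H](C)O[Si](C)(C)C(C)(C)C)O
F4 | step 43 | stannyl iodoacrylate: (Z)-3-iodoacrylate of F3 | C[Sn](C)(C)/C(C)=C\C[C@H](O[Si](C)(C)C(C)(C)C)C[C@@H](O[Si](C)(C)C(C)(C)C)C[C@H](O[Si](C)(C)C(C)(C)C)C[C@@H](O[Si](C)(C)C(C)(C)C)C[C@H](O[Si](C)(C)C(C)(C)C)C[C@@H](O[Si](C)(C)C(C)(C)C)[C@@H](C)[C@H](O[Si](C)(C)C(C)(C)C)/C(C)=C\C[C@H](O[Si](C)(C)C(C)(C)C)CCC[C@H](O[Si](C)(C)C(C)(C)C)CCC[C@H](O[Si](C)(C)C(C)(C)C)CCCCCC/C=C\C[C@@H]([C@@H](C)[C@H](O[Si](C)(C)C(C)(C)C)CCCCC[C@@H](C)O[Si](C)(C)C(C)(C)C)OC(=O)/C=C\I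
F0 | step 22 | none | none
F5 | step 28 | 1,1-dibromoalkene from 37 (CBr2 in place of the aldehyde oxygen) | BrC(Br)=CC[C@H](O[Si](C)(C)C(C)(C)C)C[C@@H](O[Si](C)(C)C(C)(C)C)C[C@H](O[Si](C)(C)C(C)(C)C)C[C@@H](O[Si](C)(C)C(C)(C)C)C[C@H](O[Si](C)(C)C(C)(C)C)C[C@@H](O[Si](C)(C)C(C)(C)C)[C@@H](C)[C@H](O[Si](C)(C)C(C)(C)C)/C(C)=C\C[C@H](O[Si](C)(C)C(C)(C)C)CCC[C@H](O[Si](C)(C)C(C)(C)C)CCC[C@H](O[Si](C)(C)C(C)(C)C)CCBr
F6 | step 28 | C4–C33 (Z)-vinyl bromide (bromine cis to C6) | Br/C(C)=C\C[C@H](O[Si](C)(C)C(C)(C)C)C[C@@H](O[Si](C)(C)C(C)(C)C)C[C@H](O[Si](C)(C)C(C)(C)C)C[C@@H](O[Si](C)(C)C(C)(C)C)C[C@H](O[Si](C)(C)C(C)(C)C)C[C@@H](O[Si](C)(C)C(C)(C)C)[C@@H](C)[C@H](O[Si](C)(C)C(C)(C)C)/C(C)=C\C[C@H](O[Si](C)(C)C(C)(C)C)CCC[C@H](O[Si](C)(C)C(C)(C)C)CCC[C@H](O[Si](C)(C)C(C)(C)C)CCBr
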